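**Strategy.** With the side chain numbered C1' (OCH2) to C8' (lactone carbonyl), the lactone ring is read as a masked ketone aldol: the oxygens on C5' and C7' are 1,3-related across C6'H2, and C7' is a fully substituted carbinol carrying CH3 and C8'. A nitrile oxide centred on C5' therefore adds to 2-methylprop-2-en-1-ol under zinc/tartrate control, forming C5'–C6' and O–C7', closing the 4,5-dihydroisoxazole ring and setting C7' in one operation. Its precursor is the coumarin-bearing (3E)-3-methylpent-3-enal oxime. C8' is then oxidised before the N–O bond is cleaved, so no vicinal diol ever meets an oxidant, and reduction at C5' closes the lactone ring.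

Key step: step 6

Assumption: (R,R)-tartrate, which gives the (R)-dihydroisoxazole from allyl alcohol, is taken to induce the same facial sense on the 2-methyl alkene (5R), and the (R)-oxazaborolidine is chosen on the premise that the C6' arm is the larger ketone substituent; in either case the enantiomeric reagent is used if the sense proves opposite.

**Step 1**
Reactants: 1 tert-butyl(but-3-yn-1-yloxy)dimethylsilane
Product: 4 (2E)-5-{[tert-butyl(dimethyl)silyl]oxy}-3-methylpent-2-en-1-ol, via alkenylalane 2 (not isolated), via lithium alanate 3 (not isolated)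
Conditions: Me3Al (2.5 equiv), Cp2ZrCl2 (0.25 equiv), CH2Cl2, 0 °C to rt; volatiles removed; n-BuLi, hexane, 0 °C; (CH2O)n, THF, rt; aq. NH4Cl
Reagents that add atoms: trimethylaluminium, C[Al](C)C; formaldehyde (from paraformaldehyde), C=O
Why: Zirconocene-catalysed Negishi carboalumination adds CH3 and Al syn across the terminal alkyne with Al on the terminal carbon, and hydroxymethylation of the derived alanate with formaldehyde occurs with retention at the alkenyl carbon, which fixes the (E)-C2'=C3' geometry.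

**Step 2**
Reactants: 4 (2E)-5-{[tert-butyl(dimethyl)silyl]oxy}-3-methylpent-2-en-1-ol; 5 7-hydroxy-8-methoxy-2H-chromen-2-one
Product: 6 7-{[(2E)-5-{[tert-butyl(dimethyl)silyl]oxy}-3-methylpent-2-en-1-yl]oxy}-8-methoxy-2H-chromen-2-one
Conditions: PPh3, DIAD, THF, 0 °C to rt
Reagents that add atoms: none
Why: Mitsunobu etherification: the acidic 7-OH of the coumarin displaces the activated primary allylic oxygen at C1' by SN2, so the position and geometry of the alkene are retained.

**Step 3**
Reactants: 6 7-{[(2E)-5-{[tert-butyl(dimethyl)silyl]oxy}-3-methylpent-2-en-1-yl]oxy}-8-methoxy-2H-chromen-2-one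
Product: 7 7-{[(2E)-5-hydroxy-3-methylpent-2-en-1-yl]oxy}-8-methoxy-2H-chromen-2-one
Conditions: HF·pyridine, pyridine, THF, 0 °C to rt
Reagents that add atoms: none
Why: Fluoride-induced desilylation of a primary silyl ether; the pyridine-buffered reagent should leave the allyl aryl ether and the coumarin lactone intact.

**Step 4**
Reactants: 7 7-{[(2E)-5-hydroxy-3-methylpent-2-en-1-yl]oxy}-8-methoxy-2H-chromen-2-one
Product: 8 (3E)-5-[(8-methoxy-2-oxo-2H-chromen-7-yl)oxy]-3-methylpent-3-enal
Conditions: Dess–Martin periodinane, pyridine, CH2Cl2, 0 °C; crude aldehyde used at once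
Reagents that add atoms: none
Why: Dess–Martin oxidation runs under neutral, buffered conditions at low temperature, which should keep the C2'=C3' alkene out of conjugation with the new β,γ-unsaturated aldehyde.

**Step 5**
Reactants: 8 (3E)-5-[(8-methoxy-2-oxo-2H-chromen-7-yl)oxy]-3-methylpent-3-enal
Product: 9 (3E)-5-[(8-methoxy-2-oxo-2H-chromen-7-yl)oxy]-3-methylpent-3-enal oxime
Conditions: NH2OH·HCl, NaOAc, EtOH/H2O, 0 °C to rt
Reagents that add atoms: hydroxylamine hydrochloride, Cl.NO
Why: Oxime formation (condensation with hydroxylamine at buffered pH) is fast and converts the labile aldehyde into a stable nitrile oxide precursor; both C=N isomers lead to the same dipole.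

**Step 6**
Reactants: 9 (3E)-5-[(8-methoxy-2-oxo-2H-chromen-7-yl)oxy]-3-methylpent-3-enal oxime; 10 2-methylprop-2-en-1-ol
Product: 13 7-{[(2E)-4-[(5R)-5-(hydroxymethyl)-5-methyl-4,5-dihydroisoxazol-3-yl]-3-methylbut-2-en-1-yl]oxy}-8-methoxy-2H-chromen-2-one, via hydroximoyl chloride 11 (not isolated), via nitrile oxide 12 (not isolated)
Conditions: NCS, pyridine (cat.), CHCl3, rt; H2O wash, drying; solution added over 2 h to 10, Et2Zn (2 equiv), (R,R)-diisopropyl tartrate (1 equiv), 1,4-dioxane, CHCl3, 0 °C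
Reagents that add atoms: none
Why: N-Chlorosuccinimide chlorinates the oxime carbon to the hydroximoyl chloride, whose O–H is deprotonated by an ethylzinc unit so that loss of chloride releases the nitrile oxide on zinc, next to the allylic alkoxide held in a tartrate-bridged zinc complex, and the dipole then adds to the alkene in a concerted (3+2) cycloaddition. The closest known reaction type is the diethylzinc/tartrate-mediated asymmetric nitrile oxide cycloaddition to allylic alcohols, including 2-substituted ones. The 4,5-dihydroisoxazole ring is closed intermolecularly by this single cycloaddition, C5'–C6' and O–C7' being formed together, so no separate cyclisation event is needed. The new stereocentre C7' is controlled by the tartrate ligand, which through the zinc-bound alkoxide exposes one face of the 1,1-disubstituted alkene to the zinc-bound dipole; the (R,R)-ester is expected to give 5R. The step needs regioselectivity (oxygen to the disubstituted carbon, secured by the 1,1-disubstitution and the alkoxide delivery), enantiofacial selectivity (tartrate) and chemoselectivity over furoxan formation and over the C2'=C3' and coumarin C3=C4 alkenes (slow addition of the chloride and delivery to the alkoxide-bound alkene).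

**Step 7**
Reactants: 13 7-{[(2E)-4-[(5R)-5-(hydroxymethyl)-5-methyl-4,5-dihydroisoxazol-3-yl]-3-methylbut-2-en-1-yl]oxy}-8-methoxy-2H-chromen-2-one
Product: 15 (5R)-3-{(2E)-4-[(8-methoxy-2-oxo-2H-chromen-7-yl)oxy]-2-methylbut-2-en-1-yl}-5-methyl-4,5-dihydroisoxazole-5-carboxylic acid, via isoxazoline aldehyde 14 (not isolated)
Conditions: TEMPO (0.2 equiv), PhI(OAc)2 (2.5 equiv), MeCN/H2O (1:1), rt
Reagents that add atoms: water, O
Why: TEMPO-catalysed oxidation with PhI(OAc)2 in aqueous acetonitrile takes the primary alcohol through the non-enolisable aldehyde hydrate to the acid, and because O7' is still tied up in the N–O bond no vicinal diol is exposed to glycol cleavage.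

**Step 8**
Reactants: 15 (5R)-3-{(2E)-4-[(8-methoxy-2-oxo-2H-chromen-7-yl)oxy]-2-methylbut-2-en-1-yl}-5-methyl-4,5-dihydroisoxazole-5-carboxylic acid
Product: 16 methyl (5R)-3-{(2E)-4-[(8-methoxy-2-oxo-2H-chromen-7-yl)oxy]-2-methylbut-2-en-1-yl}-5-methyl-4,5-dihydroisoxazole-5-carboxylate
Conditions: MeI, KHCO3, DMF, 0 °C to rt
Reagents that add atoms: iodomethane, CI
Why: SN2 O-methylation of the potassium carboxylate (ester formation) under weakly basic conditions that should not open the coumarin or the dihydroisoxazole.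

**Step 9**
Reactants: 16 methyl (5R)-3-{(2E)-4-[(8-methoxy-2-oxo-2H-chromen-7-yl)oxy]-2-methylbut-2-en-1-yl}-5-methyl-4,5-dihydroisoxazole-5-carboxylate
Product: 18 methyl (2R,6E)-2-hydroxy-8-[(8-methoxy-2-oxo-2H-chromen-7-yl)oxy]-2,6-dimethyl-4-oxooct-6-enoate, via hydroxy imine 17 (not isolated)
Conditions: Mo(CO)6 (0.5 equiv), MeCN/H2O (15:1), 80 °C
Reagents that add atoms: water, O
Why: Mo(CO)6-mediated reductive N–O cleavage followed by hydrolysis of the imine unmasks the β-hydroxy ketone (the ketone aldol) without affecting C7', the alkenes or the esters.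

**Step 10**
Reactants: 18 methyl (2R,6E)-2-hydroxy-8-[(8-methoxy-2-oxo-2H-chromen-7-yl)oxy]-2,6-dimethyl-4-oxooct-6-enoate
Product: 20 7-{[(2E)-4-[(2S,4R)-4-hydroxy-4-methyl-5-oxooxolan-2-yl]-3-methylbut-2-en-1-yl]oxy}-8-methoxy-2H-chromen-2-one, via hydroxy ester 19 (not isolated)
Conditions: (R)-Me-CBS oxazaborolidine (0.3 equiv), catecholborane (3 equiv), toluene, −78 to −40 °C; MeOH quench; PPTS (cat.), rt
Reagents that add atoms: none
Why: Corey–Bakshi–Shibata reduction should deliver hydride to the Re face of the C5' ketone, the C6' arm attached to the fully substituted C7' acting as the larger group, which sets (S)-C5' under reagent control; catecholborane caps the tertiary hydroxyl so that no internal hydride delivery competes, and the γ-hydroxy ester then lactonises with loss of methanol.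

**Compound list**
1 | tert-butyl(but-3-yn-1-yloxy)dimethylsilane | C#CCCO[Si](C)(C)C(C)(C)C | starting material
2 | [(1E)-4-{[tert-butyl(dimethyl)silyl]oxy}-2-methylbut-1-en-1-yl]dimethylalane | C[Al](C)/C=C(\C)CCO[Si](C)(C)C(C)(C)C | intermediate
3 | lithium butyl[(1E)-4-{[tert-butyl(dimethyl)silyl]oxy}-2-methylbut-1-en-1-yl]dimethylalanate | [Li+].CCCC[Al-](C)(C)/C=C(\C)CCO[Si](C)(C)C(C)(C)C | intermediate
4 | (2E)-5-{[tert-butyl(dimethyl)silyl]oxy}-3-methylpent-2-en-1-ol | OC/C=C(\C)CCO[Si](C)(C)C(C)(C)C | intermediate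
5 | 7-hydroxy-8-methoxy-2H-chromen-2-one (7-hydroxy-8-methoxycoumarin) | COc1c(O)ccc2ccc(=O)oc12 | starting material
6 | 7-{[(2E)-5-{[tert-butyl(dimethyl)silyl]oxy}-3-methylpent-2-en-1-yl]oxy}-8-methoxy-2H-chromen-2-one | COc1c(OC/C=C(\C)CCO[Si](C)(C)C(C)(C)C)ccc2ccc(=O)oc12 | intermediate
7 | 7-{[(2E)-5-hydroxy-3-methylpent-2-en-1-yl]oxy}-8-methoxy-2H-chromen-2-one | COc1c(OC/C=C(\C)CCO)ccc2ccc(=O)oc12 | intermediate
8 | (3E)-5-[(8-methoxy-2-oxo-2H-chromen-7-yl)oxy]-3-methylpent-3-enal | COc1c(OC/C=C(\C)CC=O)ccc2ccc(=O)oc12 | intermediate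
9 | (3E)-5-[(8-methoxy-2-oxo-2H-chromen-7-yl)oxy]-3-methylpent-3-enal oxime (C=N isomer mixture) | COc1c(OC/C=C(\C)CC=NO)ccc2ccc(=O)oc12 | intermediate
10 | 2-methylprop-2-en-1-ol | C=C(C)CO | starting material
11 | (3E)-N-hydroxy-5-[(8-methoxy-2-oxo-2H-chromen-7-yl)oxy]-3-methylpent-3-enimidoyl chloride | COc1c(OC/C=C(\C)CC(Cl)=NO)ccc2ccc(=O)oc12 | intermediate
12 | (3E)-5-[(8-methoxy-2-oxo-2H-chromen-7-yl)oxy]-3-methylpent-3-enenitrile oxide | COc1c(OC/C=C(\C)CC#[N+][O-])ccc2ccc(=O)oc12 | intermediate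
13 | 7-{[(2E)-4-[(5R)-5-(hydroxymethyl)-5-methyl-4,5-dihydroisoxazol-3-yl]-3-methylbut-2-en-1-yl]oxy}-8-methoxy-2H-chromen-2-one | COc1c(OC/C=C(\C)CC2=NO[C@@](C)(CO)C2)ccc2ccc(=O)oc12 | intermediate
14 | (5R)-3-{(2E)-4-[(8-methoxy-2-oxo-2H-chromen-7-yl)oxy]-2-methylbut-2-en-1-yl}-5-methyl-4,5-dihydroisoxazole-5-carbaldehyde | COc1c(OC/C=C(\C)CC2=NO[C@@](C)(C=O)C2)ccc2ccc(=O)oc12 | intermediate
15 | (5R)-3-{(2E)-4-[(8-methoxy-2-oxo-2H-chromen-7-yl)oxy]-2-methylbut-2-en-1-yl}-5-methyl-4,5-dihydroisoxazole-5-carboxylic acid | COc1c(OC/C=C(\C)CC2=NO[C@@](C)(C(=O)O)C2)ccc2ccc(=O)oc12 | intermediate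
16 | methyl (5R)-3-{(2E)-4-[(8-methoxy-2-oxo-2H-chromen-7-yl)oxy]-2-methylbut-2-en-1-yl}-5-methyl-4,5-dihydroisoxazole-5-carboxylate | COc1c(OC/C=C(\C)CC2=NO[C@@](C)(C(=O)OC)C2)ccc2ccc(=O)oc12 | intermediate
17 | methyl (2R,6E)-2-hydroxy-4-imino-8-[(8-methoxy-2-oxo-2H-chromen-7-yl)oxy]-2,6-dimethyloct-6-enoate | COc1c(OC/C=C(\C)CC(=N)C[C@@](C)(O)C(=O)OC)ccc2ccc(=O)oc12 | intermediate
18 | methyl (2R,6E)-2-hydroxy-8-[(8-methoxy-2-oxo-2H-chromen-7-yl)oxy]-2,6-dimethyl-4-oxooct-6-enoate | COc1c(OC/C=C(\C)CC(=O)C[C@@](C)(O)C(=O)OC)ccc2ccc(=O)oc12 | intermediate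
19 | methyl (2R,4S,6E)-2,4-dihydroxy-8-[(8-methoxy-2-oxo-2H-chromen-7-yl)oxy]-2,6-dimethyloct-6-enoate | COc1c(OC/C=C(\C)C[C@H](O)C[C@@](C)(O)C(=O)OC)ccc2ccc(=O)oc12 | intermediate
20 | 7-{[(2E)-4-[(2S,4R)-4-hydroxy-4-methyl-5-oxooxolan-2-yl]-3-methylbut-2-en-1-yl]oxy}-8-methoxy-2H-chromen-2-one | COc1c(OC/C=C(\C)C[C@H]2C[C@@](C)(O)C(=O)O2)ccc2ccc(=O)oc12 | target

**Step count.** Total: 10 steps. Longest linear sequence: 10 steps (1 to 20); compounds 5 and 10 enter as purchased materials.

**Steps most likely to fail**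

1. Step 6. Enantiofacial discrimination on the 2-methyl alkene may be insufficient, and dimerisation of the nitrile oxide may outrun the cycloaddition. The fallback sets out from 9 and returns at 16, replacing asymmetric induction by a racemic cycloaddition and resolution. Oxime 9 is chlorinated as before and chloride 11 is treated with methyl methacrylate and Et3N in CH2Cl2 at 0 °C. Nitrile oxide 12 should add with the same regiochemistry to give racemic methyl 3-{(2E)-4-[(8-methoxy-2-oxo-2H-chromen-7-yl)oxy]-2-methylbut-2-en-1-yl}-5-methyl-4,5-dihydroisoxazole-5-carboxylate F1. Its enantiomers are separated by preparative chromatography on a chiral stationary phase; the (5R)-enantiomer is 16, and steps 7 and 8 are then not needed.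

2. Step 10. Facial selectivity at C5' may be poor, because both ketone substituents are methylene groups and the catalyst has little to distinguish. The fallback sets out from 18 and returns at 20, replacing reagent control by chelate control followed by inversion. Zn(BH4)2 (Et2O, −20 °C) is expected, through a zinc chelate spanning the ketone, the tertiary hydroxyl and the ester, to favour methyl (2R,4R,6E)-2,4-dihydroxy-8-[(8-methoxy-2-oxo-2H-chromen-7-yl)oxy]-2,6-dimethyloct-6-enoate F2. This lactonises to the C5'-epimer 7-{[(2E)-4-[(2R,4R)-4-hydroxy-4-methyl-5-oxooxolan-2-yl]-3-methylbut-2-en-1-yl]oxy}-8-methoxy-2H-chromen-2-one F3. Saponification (LiOH, THF/H2O, 0 °C, then buffering to pH 4–5, which recloses any opened coumarin) gives (2R,4R,6E)-2,4-dihydroxy-8-[(8-methoxy-2-oxo-2H-chromen-7-yl)oxy]-2,6-dimethyloct-6-enoic acid F4. Mitsunobu lactonisation (PPh3, DIAD, THF, high dilution) then closes the ring by SN2 attack of the carboxylate on C5' with inversion, giving 20.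

3. Step 4. The C2'=C3' alkene may migrate into conjugation with the new aldehyde, or lose its geometry, during oxidation or handling. The fallback sets out from 7 and returns at 9, avoiding the aldehyde altogether. Alcohol 7 is converted (I2, PPh3, imidazole, CH2Cl2) into 7-{[(2E)-5-iodo-3-methylpent-2-en-1-yl]oxy}-8-methoxy-2H-chromen-2-one F5. Kornblum displacement (NaNO2, phloroglucinol, DMF) gives 8-methoxy-7-{[(2E)-3-methyl-5-nitropent-2-en-1-yl]oxy}-2H-chromen-2-one F6. Partial reduction of the primary nitro group (SnCl2, PhSH, Et3N, MeCN) should then deliver oxime 9 directly.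

**Further compounds**
F1 | step 6 | racemic methyl 3-{(2E)-4-[(8-methoxy-2-oxo-2H-chromen-7-yl)oxy]-2-methylbut-2-en-1-yl}-5-methyl-4,5-dihydroisoxazole-5-carboxylate | COc1c(OC/C=C(\C)CC2=NOC(C)(C(=O)OC)C2)ccc2ccc(=O)oc12
F2 | step 10 | methyl (2R,4R,6E)-2,4-dihydroxy-8-[(8-methoxy-2-oxo-2H-chromen-7-yl)oxy]-2,6-dimethyloct-6-enoate | COc1c(OC/C=C(\C)C[C@@H](O)C[C@@](C)(O)C(=O)OC)ccc2ccc(=O)oc12
F3 | step 10 | 7-{[(2E)-4-[(2R,4R)-4-hydroxy-4-methyl-5-oxooxolan-2-yl]-3-methylbut-2-en-1-yl]oxy}-8-methoxy-2H-chromen-2-one | COc1c(OC/C=C(\C)C[C@@H]2C[C@@](C)(O)C(=O)O2)ccc2ccc(=O)oc12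
F4 | step 10 | (2R,4R,6E)-2,4-dihydroxy-8-[(8-methoxy-2-oxo-2H-chromen-7-yl)oxy]-2,6-dimethyloct-6-enoic acid | COc1c(OC/C=C(\C)C[C@@H](O)C[C@@](C)(O)C(=O)O)ccc2ccc(=O)oc12
F5 | step 4 | 7-{[(2E)-5-iodo-3-methylpent-2-en-1-yl]oxy}-8-methoxy-2H-chromen-2-one | COc1c(OC/C=C(\C)CCI)ccc2ccc(=O)oc12
F6 | step 4 | 8-methoxy-7-{[(2E)-3-methyl-5-nitropent-2-en-1-yl]oxy}-2H-chromen-2-one | COc1c(OC/C=C(\C)CC[N+](=O)[O-])ccc2ccc(=O)oc12
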